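**Retrosynthetic overview**

1. Numbering: ring A is C1 (quaternary, bears C12H2–O), C2, C3 (OH), C4 (OAc), C5 (CMe2), C6; the cage arms are C6–C7–C8, C1–C9 and C6–C11(OAc)–C10(Me); C8–C9–C10 is the cyclopropane. The plan rests on C1: this fully substituted one-carbon bridge between C6 and C9 is the blocked sp3 carbon of a ring-A-fused cyclopentadiene C6=C11–C10=C9, and its C12 oxygen lies over the C7–C8 bridge.
2. Disconnections, last to first: C8–C10 and C11–OAc (oxidative decarboxylation of a C8 acid, homoallyl to cyclopropylcarbinyl cation); C6–C7 and C8–C9 (intramolecular Diels–Alder reaction of the C12 acrylate); C3/C4 diol (osmylation); C3=C4 (ring-closing metathesis); C5–C6 (Nicholas alkylation); C1 (auxiliary-controlled lactam alkylation).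
3. Ring order: cyclopentenone (C1 set), then ring A, then bicyclo[2.2.1]heptene and six-membered lactone together in the key step, then the cyclopropane.
4. Design choices: a removable C11 silyloxy group makes the diene electron-rich and turns the electronic regiochemical preference toward the orientation that sterics also favour. C3 is held as a TBS ether to the last step and C4 is acetylated together with C12, because a free C3/C4 diol would acetylate at C3 first. C12 is acetylated before the decarboxylation so that its oxygen cannot trap the C8 cation.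

Key step: step 17

Remark: the second alkylation of the bicyclic lactam is assumed to take the usual endo course (electrophile anti to the angular ethyl group); reversing the order of the two alkylations would lead to the enantiomeric series.

**Route**

Step 1
Reactants: 1 (S)-valinol; 2 4-oxohexanoic acid
Product: 3 bicyclic lactam (3S,7aR)-7a-ethyl-3-isopropyltetrahydropyrrolo[2,1-b]oxazol-5(6H)-one
Conditions: toluene, reflux, Dean–Stark trap
Reagents that add atoms: none
Why: Meyers bicyclic lactam formation (amide formation and N,O-ketalization of a γ-keto acid with an amino alcohol) should give the cis lactam under thermodynamic control, with the angular ethyl group on the same face as the isopropyl group.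

Step 2
Reactants: 3 bicyclic lactam; 4 formaldehyde
Product: 5 6-(hydroxymethyl) lactam (both C6 epimers)
Conditions: LiN(iPr)2, THF, −78 °C; CH2O (gas, from cracked paraformaldehyde), −78 °C
Reagents that add atoms: none
Why: Aldol hydroxymethylation of the lithium lactam enolate introduces C12; the new centre is planarized again in step 4, so its configuration does not matter.

Step 3
Reactants: 5 6-(hydroxymethyl) lactam
Product: 6 6-[(4-methoxybenzyloxy)methyl] lactam (both C6 epimers)
Conditions: NaH, 4-methoxybenzyl chloride, Bu4NI (cat.), DMF, 0 °C to rt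
Reagents that add atoms: 4-methoxybenzyl chloride, COc1ccc(CCl)cc1
Why: Williamson ether synthesis; the PMB ether survives all steps up to the enone and can later be removed oxidatively beside enone, silyl ether and acetate.

Step 4
Reactants: 6 PMB ether lactam; 7 allyl bromide
Product: 8 6-allyl-6-[(4-methoxybenzyloxy)methyl] lactam (allyl anti and CH2OPMB syn to the 7a-ethyl group)
Conditions: LiN(iPr)2, THF, −78 °C; allyl bromide, −78 to −20 °C; chromatographic removal of the minor epimer
Reagents that add atoms: none
Why: Meyers endo alkylation: the second electrophile should enter the lactam enolate anti to the angular ethyl group, which sets quaternary C1 (allyl = C2 branch, CH2OPMB = C12) in the configuration of the target.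

Step 5
Reactants: 8 dialkylated lactam
Product: 10 keto aldehyde 2-allyl-2-[(4-methoxybenzyloxy)methyl]-4-oxohexanal, via carbinolamine 9 (not isolated)
Conditions: NaAlH2(OCH2CH2OMe)2, toluene, −20 °C to rt; then 1 M Bu4N H2PO4, EtOH/H2O, reflux
Reagents that add atoms: water, O
Why: Partial hydride reduction of the lactam to the carbinolamine, then mild acidic hydrolysis of the N,O-aminal, releases aldehyde C9 and ketone C11 and frees the auxiliary; C1 is quaternary and cannot epimerize.

Step 6
Reactants: 10 keto aldehyde
Product: 12 (R)-4-allyl-4-[(4-methoxybenzyloxy)methyl]-2-methylcyclopent-2-en-1-one (C11=O, C10–Me, C9=CH, C1 quaternary, C6H2), via aldol adduct 11 (not isolated)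
Conditions: KOH, EtOH, rt to 50 °C
Reagents that add atoms: none
Why: Intramolecular aldol condensation: only the ethyl-ketone methylene C10 can reach the non-enolizable aldehyde C9 through a five-membered ring, and dehydration gives the 2-methylcyclopentenone.

Step 7
Reactants: 12 cyclopentenone
Product: 13 TBS dienol ether C6=C11(OTBS)–C10(Me)=C9
Conditions: TBSOTf, Et3N, CH2Cl2, 0 °C
Reagents that add atoms: tert-butyldimethylsilyl triflate, CC(C)(C)[Si](C)(C)OS(=O)(=O)C(F)(F)F
Why: Soft enolization (silyl triflate and amine) at C6, the only enolizable position of the enone, gives the cross-conjugated enol silane needed as the carbon nucleophile.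

Step 8
Reactants: 13 TBS dienol ether; 14 2-methylbut-3-yn-2-ol
Product: 17 C6-(2-methylbut-3-yn-2-yl) cyclopentenone (C6 epimers), via Co2(CO)6 complex of the alkynol 15 (not isolated), via Co2(CO)6 complex of the alkylated ketone 16 (not isolated)
Conditions: 14, Co2(CO)8, CH2Cl2, rt; then 13, BF3·OEt2, −78 to −20 °C; then I2, THF, rt
Reagents that add atoms: none
Why: Nicholas reaction: the cobalt-stabilized tertiary propargylic cation alkylates the enol silane at C6 and forms the congested C5–C6 bond with the gem-dimethyl carbon, without allenyl by-products; iodine then removes the cobalt, and the C6 configuration is corrected in step 10.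

Step 9
Reactants: 17 alkyne
Product: 18 C6-(2-methylbut-3-en-2-yl) cyclopentenone (C6 epimers)
Conditions: H2 (1 atm), Pd/CaCO3 poisoned with Pb(OAc)2, quinoline, EtOAc, rt
Reagents that add atoms: none
Why: Lindlar semihydrogenation of the terminal alkyne stops at the vinyl group and should leave the allyl group and the enone untouched.

Step 10
Reactants: 18 diene
Product: 19 cis-fused bicyclic enone (ring A cyclohexene C3=C4; H6 cis to C12)
Conditions: second-generation Grubbs catalyst (5 mol %), CH2Cl2, 40 °C; then DBU, rt
Reagents that add atoms: none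
Why: Ring-closing metathesis of the allyl and vinyl groups closes ring A with loss of ethylene, and base equilibration at C6 (α to the C11 ketone) should converge the epimers on the less strained cis-fused ketone.

Step 11
Reactants: 19 bicyclic enone
Product: 20 C3,C4-cis-diol (both hydroxyls cis to C12)
Conditions: OsO4 (5 mol %), N-methylmorpholine N-oxide, acetone/H2O, 0 °C to rt
Reagents that add atoms: N-methylmorpholine N-oxide, C[N+]1([O-])CCOCC1; water, O
Why: Upjohn dihydroxylation: syn addition to the isolated C3=C4 bond (the enone C9=C10 is deactivated) should occur on the convex face of the cis-fused bicycle, which carries H6 and C12; the other face is closed by the five-membered ring and a C5 methyl group, so C3 and C4 are set cis to C12.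

Step 12
Reactants: 20 diol
Product: 21 C3 TBS ether
Conditions: TBSCl (1.1 equiv), imidazole, DMF, 0 °C
Reagents that add atoms: tert-butyldimethylsilyl chloride, CC(C)(C)[Si](C)(C)Cl
Why: Selective silylation: C3–OH has a methylene neighbour, whereas C4–OH is neopentyl beside CMe2 and should not react with one equivalent.

Step 13
Reactants: 21 C3 TBS ether
Product: 22 C3 TBS ether C4 acetate
Conditions: Ac2O, Et3N, DMAP (cat.), CH2Cl2, rt
Reagents that add atoms: acetic anhydride, CC(=O)OC(C)=O
Why: DMAP-catalysed acetylation of the remaining hindered C4–OH masks it against the silyl triflate of step 16; this acetate is lost in step 20 and renewed in step 21.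

Step 14
Reactants: 22 PMB ether
Product: 23 C12 alcohol
Conditions: DDQ, CH2Cl2/pH 7 phosphate buffer, 0 °C to rt
Reagents that add atoms: none
Why: Oxidative PMB cleavage by DDQ (hydride abstraction, hemiacetal hydrolysis) frees C12–OH without touching enone, silyl ether or acetate.

Step 15
Reactants: 23 C12 alcohol; 24 acryloyl chloride
Product: 25 C12 acrylate
Conditions: Et3N, CH2Cl2, −40 to 0 °C
Reagents that add atoms: none
Why: O-Acylation of the primary neopentyl alcohol with an acid chloride installs the tethered dienophile.

Step 16
Reactants: 25 C12 acrylate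
Product: 26 ring-fused 11-silyloxy cyclopentadiene C12 acrylate (C6=C11(OTBS)–C10(Me)=C9)
Conditions: TBSOTf, Et3N, CH2Cl2, 0 °C to rt; rapid filtration through basic alumina
Reagents that add atoms: tert-butyldimethylsilyl triflate, CC(C)(C)[Si](C)(C)OS(=O)(=O)C(F)(F)F
Why: Soft enolization removes H6, the only α-hydrogen of the ketone, and gives the 2-silyloxy diene; its sp3 carbon C1 is quaternary, so the diene cannot isomerize by 1,5-hydrogen shifts.

Step 17
Reactants: 26 silyloxy diene acrylate
Product: 27 lactone-bridged bicyclo[2.2.1]heptene silyl enol ether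
Conditions: toluene (0.01 M), BHT (cat.), 110 °C, sealed tube
Reagents that add atoms: none
Why: Thermal, concerted suprafacial [4+2] cycloaddition of the tethered acrylate to the diene C6=C11–C10=C9, a normal-electron-demand intramolecular Diels–Alder reaction of a 5,5-disubstituted cyclopentadiene tethered from its sp3 carbon. The new bonds C6–C7 and C8–C9 close the bicyclo[2.2.1]heptene (the two dienophile carbons bridge the diene termini) and the six-membered lactone C1–C12–O–C(=O)–C8–C9 (tether plus one new bond). C6 and C9 are set because the tether can deliver the alkene only to the diene face that carries C12, and C8 is set because the short tether forces the carbonyl to lie syn to the C1 bridge. The step needs regioselectivity, CH2 (C7) to C6 and the carbonyl-bearing C8 to C9, since both orientations would close a six-membered lactone. The C11 silyloxy group places the largest HOMO coefficient on C6, which pairs with the acrylate β-carbon, and the quaternary C5 beside C6 disfavours bonding of the substituted α-carbon there, so electronic and steric bias point the same way. Heating is needed because the ester must reach its less favoured s-cis rotamer, and BHT suppresses acrylate polymerization.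

Step 18
Reactants: 27 silyl enol ether
Product: 28 C11 enol triflate
Conditions: CsF, PhNTf2, DME, rt
Reagents that add atoms: N-phenylbis(trifluoromethanesulfonimide), O=S(=O)(N(c1ccccc1)S(=O)(=O)C(F)(F)F)C(F)(F)F
Why: Fluoride cleaves the enol silane to the regiodefined C10=C11 enolate, which is triflated in situ; the alkyl TBS ether at C3 should react much more slowly than the enol silane.

Step 19
Reactants: 28 enol triflate
Product: 29 lactone-bridged bicycloheptene (C10=C11 with H at C11)
Conditions: Pd(OAc)2 (5 mol %), PPh3, HCO2H, n-Bu3N, DMF, 60 °C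
Reagents that add atoms: none
Why: Palladium-catalysed formate reduction of an enol triflate (oxidative addition to zerovalent palladium, formate exchange, loss of CO2, reductive elimination) removes the activating oxygen and leaves the trisubstituted C10=C11 alkene.

Step 20
Reactants: 29 lactone; 7 allyl bromide
Product: 31 C8 allyl ester with free C12–OH and C4–OH, via potassium carboxylate 30 (not isolated)
Conditions: KOH, MeOH/H2O/THF, 50 °C; KH2PO4 to pH 8, evaporate; allyl bromide, DMF, 0 °C to rt
Reagents that add atoms: potassium hydroxide, [K+].[OH-]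
Why: Saponification opens the lactone and removes the C4 acetate, and O-alkylation of the carboxylate salt under non-acidic conditions traps the acid as its allyl ester before it can relactonize.

Step 21
Reactants: 31 hydroxy allyl ester
Product: 32 C12,C4-diacetate allyl ester
Conditions: Ac2O, DMAP, pyridine, rt to 40 °C
Reagents that add atoms: acetic anhydride, CC(=O)OC(C)=O
Why: DMAP-catalysed acetylation of the two free hydroxyls places the acetates of the target at C12 and C4 while C3 stays silylated, and ends the risk of relactonization.

Step 22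
Reactants: 32 allyl ester
Product: 33 C8 carboxylic acid
Conditions: Pd(PPh3)4 (5 mol %), morpholine, THF, rt
Reagents that add atoms: none
Why: Tsuji–Trost deallylation (π-allyl formation on zerovalent palladium, capture by morpholine) frees the acid without affecting the acetates.

Step 23
Reactants: 33 C8 carboxylic acid
Product: 34 C3 TBS ether of the target (cyclopropane C8–C9–C10 closed, C11–OAc)
Conditions: Pb(OAc)4, pyridine, benzene, 80 °C, argon
Reagents that add atoms: lead tetraacetate, CC(=O)O[Pb](OC(C)=O)(OC(C)=O)OC(C)=O
Why: Kochi-type oxidative decarboxylation: the lead carboxylate loses CO2, the C8 radical is oxidized by tetravalent lead to the cation, the C10=C11 bond closes C8–C10 (homoallyl to cyclopropylcarbinyl, as for 5-norbornene-2-carboxylic acids), and acetate should add to C11 on its open face, toward C7 and away from the C2 methylene of ring A, which is the configuration of the target.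

Step 24
Reactants: 34 C3 TBS ether
Product: 35 target CNP0111873.1
Conditions: HF·pyridine, pyridine/THF, 0 °C to rt
Reagents that add atoms: none
Why: Fluoride desilylation under mildly acidic conditions frees C3–OH and avoids the base-promoted acetyl migration from O4 to O3 that the cis arrangement would allow.

**Compound list**

1 | (S)-valinol | CC(C)[C@H](N)CO | starting material
2 | 4-oxohexanoic acid | CCC(=O)CCC(=O)O | starting material
3 | (3S,7aR)-7a-ethyl-3-isopropyltetrahydropyrrolo[2,1-b]oxazol-5(6H)-one | CC[C@@]12CCC(=O)N1[C@@H](C(C)C)CO2 | intermediate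
4 | formaldehyde (from paraformaldehyde) | C=O | starting material
5 | 6-(hydroxymethyl) lactam, C6 epimers | CC[C@@]12CC(CO)C(=O)N1[C@@H](C(C)C)CO2 | intermediate
6 | 6-[(4-methoxybenzyloxy)methyl] lactam, C6 epimers | CC[C@@]12CC(COCc3ccc(OC)cc3)C(=O)N1[C@@H](C(C)C)CO2 | intermediate
7 | allyl bromide | C=CCBr | starting material
8 | 6-allyl-6-[(4-methoxybenzyloxy)methyl] lactam (allyl anti to 7a-ethyl) | CC[C@@]12C[C@](COCc3ccc(OC)cc3)(CC=C)C(=O)N1[C@@H](C(C)C)CO2 | intermediate
9 | carbinolamine from reduction of the lactam carbonyl | CC[C@@]12C[C@](COCc3ccc(OC)cc3)(CC=C)C(O)N1[C@@H](C(C)C)CO2 | intermediate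
10 | 2-allyl-2-[(4-methoxybenzyloxy)methyl]-4-oxohexanal | O=C[C@@](COCc1ccc(OC)cc1)(CC=C)CC(=O)CC | intermediate
11 | aldol adduct (3-hydroxy-2-methylcyclopentanone) | CC1C(=O)C[C@](COCc2ccc(OC)cc2)(CC=C)C1O | intermediate
12 | (R)-4-allyl-4-[(4-methoxybenzyloxy)methyl]-2-methylcyclopent-2-en-1-one | CC1=C[C@@](COCc2ccc(OC)cc2)(CC=C)CC1=O | intermediate
13 | TBS dienol ether of 12 | CC1=C[C@@](COCc2ccc(OC)cc2)(CC=C)C=C1O[Si](C)(C)C(C)(C)C | intermediate
14 | 2-methylbut-3-yn-2-ol | CC(C)(O)C#C | starting material
15 | hexacarbonyldicobalt complex of 14 | CC(C)(O)C12[CH]3[Co]1(=C=O)(=C=O)(=C=O)[Co]23(=C=O)(=C=O)=C=O | intermediate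
16 | hexacarbonyldicobalt complex of 17 | CC1=C[C@@](COCc2ccc(OC)cc2)(CC=C)C(C1=O)C(C)(C)C34[CH]5[Co]3(=C=O)(=C=O)(=C=O)[Co]45(=C=O)(=C=O)=C=O | intermediate
17 | C6-(2-methylbut-3-yn-2-yl) cyclopentenone, C6 epimers | CC1=C[C@@](COCc2ccc(OC)cc2)(CC=C)C(C1=O)C(C)(C)C#C | intermediate
18 | C6-(2-methylbut-3-en-2-yl) cyclopentenone, C6 epimers | CC1=C[C@@](COCc2ccc(OC)cc2)(CC=C)C(C1=O)C(C)(C)C=C | intermediate
19 | cis-fused bicyclic enone with ring A alkene C3=C4 | COc1ccc(COC[C@]23CC=CC(C)(C)[C@H]2C(=O)C(C)=C3)cc1 | intermediate
20 | C3,C4-cis-diol (cis to C12) | COc1ccc(COC[C@]23C[C@H](O)[C@H](O)C(C)(C)[C@H]2C(=O)C(C)=C3)cc1 | intermediate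
21 | C3 TBS ether | COc1ccc(COC[C@]23C[C@H](O[Si](C)(C)C(C)(C)C)[C@H](O)C(C)(C)[C@H]2C(=O)C(C)=C3)cc1 | intermediate
22 | C3 TBS ether C4 acetate | COc1ccc(COC[C@]23C[C@H](O[Si](C)(C)C(C)(C)C)[C@H](OC(C)=O)C(C)(C)[C@H]2C(=O)C(C)=C3)cc1 | intermediate
23 | C12 alcohol | OC[C@]12C[C@H](O[Si](C)(C)C(C)(C)C)[C@H](OC(C)=O)C(C)(C)[C@H]1C(=O)C(C)=C2 | intermediate
24 | acryloyl chloride | C=CC(=O)Cl | starting material
25 | C12 acrylate enone | C=CC(=O)OC[C@]12C[C@H](O[Si](C)(C)C(C)(C)C)[C@H](OC(C)=O)C(C)(C)[C@H]1C(=O)C(C)=C2 | intermediate
26 | ring-fused 11-silyloxy cyclopentadiene C12 acrylate (key-step precursor) | C=CC(=O)OC[C@]12C[C@H](O[Si](C)(C)C(C)(C)C)[C@H](OC(C)=O)C(C)(C)C1=C(O[Si](C)(C)C(C)(C)C)C(C)=C2 | intermediate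
27 | lactone-bridged bicycloheptene silyl enol ether (key-step product) | O=C5OC[C@]12C[C@H](O[Si](C)(C)C(C)(C)C)[C@H](OC(C)=O)C(C)(C)[C@]13C[C@H]5[C@H]2C(C)=C3O[Si](C)(C)C(C)(C)C | intermediate
28 | C11 enol triflate | O=C5OC[C@]12C[C@H](O[Si](C)(C)C(C)(C)C)[C@H](OC(C)=O)C(C)(C)[C@]13C[C@H]5[C@H]2C(C)=C3OS(=O)(=O)C(F)(F)F | intermediate
29 | lactone-bridged bicycloheptene, C10=C11 | O=C5OC[C@]12C[C@H](O[Si](C)(C)C(C)(C)C)[C@H](OC(C)=O)C(C)(C)[C@]13C[C@H]5[C@H]2C(C)=C3 | intermediate
30 | potassium C8 carboxylate | OC[C@]12C[C@H](O[Si](C)(C)C(C)(C)C)[C@H](O)C(C)(C)[C@]13C[C@H](C(=O)[O-])[C@H]2C(C)=C3.[K+] | intermediate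
31 | C8 allyl ester, C12–OH and C4–OH free | OC[C@]12C[C@H](O[Si](C)(C)C(C)(C)C)[C@H](O)C(C)(C)[C@]13C[C@H](C(=O)OCC=C)[C@H]2C(C)=C3 | intermediate
32 | C12,C4-diacetate allyl ester | CC(=O)OC[C@]12C[C@H](O[Si](C)(C)C(C)(C)C)[C@H](OC(C)=O)C(C)(C)[C@]13C[C@H](C(=O)OCC=C)[C@H]2C(C)=C3 | intermediate
33 | C8 carboxylic acid | CC(=O)OC[C@]12C[C@H](O[Si](C)(C)C(C)(C)C)[C@H](OC(C)=O)C(C)(C)[C@]13C[C@H](C(=O)O)[C@H]2C(C)=C3 | intermediate
34 | C3 TBS ether of the target | CC(=O)OC[C@]12C[C@H](O[Si](C)(C)C(C)(C)C)[C@H](OC(C)=O)C(C)(C)[C@]13C[C@@H]1[C@H]2[C@]1(C)[C@H]3OC(C)=O | intermediate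
35 | CNP0111873.1 | CC(=O)OC[C@]12C[C@H](O)[C@H](OC(C)=O)C(C)(C)[C@]13C[C@@H]1[C@H]2[C@]1(C)[C@H]3OC(C)=O | target

**Step count and risks**

Total step count: 24. Longest linear sequence: 24 steps (from 1 and 2 to 35).

Steps most likely to fail:

1. Step 23 (oxidative decarboxylation). The C8 radical may be intercepted before it is oxidized, the delocalized cation may be captured at C8 instead of C11, or acetate may approach C11 from the side of C2. Fallback: set out from acid 33 and separate radical formation from ionization. A radical iododecarboxylation (PhI(OAc)2, I2, visible light, CH2Cl2) would give the homoallylic C8 iodide F1. Silver-assisted acetolysis (AgOAc, AcOH, rt) then generates the same cyclopropylcarbinyl cation under solvolytic conditions, where the C11 acetates can re-ionize and settle on the less hindered epimer. This comes back to the route at 34.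

2. Step 17 (intramolecular Diels–Alder reaction). The acrylate may add in the reversed orientation (carbonyl-bearing carbon to C6), or the cyclization may be so slow that the silyl dienol ether is lost to hydrolysis or dimerization. Fallback: set out from alcohol 23 and esterify with 2-chloroacrylic acid (DCC, DMAP, CH2Cl2) to the 2-chloroacrylate F2. Form the silyloxy diene F3 as in step 16 and warm it in toluene. The captodative chloroacrylate is a faster dienophile, and its fully substituted α-carbon should not bond to the crowded C6, so the adduct should be the α-chloro lactone F4. SmI2 in THF/MeOH at −78 °C removes the chlorine through the samarium enolate; protonation within the rigid lactone comes back to the route at 27.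

3. Step 11 (dihydroxylation). Osmylation may take the face of the five-membered ring and give the diol trans to C12. Fallback: set out from 19 and use the Woodward cis-hydroxylation (I2, AgOAc, AcOH, then wet AcOH, 90 °C). Iodine takes the face that the osmium reagent took, acetate opens the iodonium ion from the other face, and the acetoxonium ion places both oxygens there. This gives the hydroxy acetate F5 (with its regioisomer); K2CO3 in MeOH removes the acetyl group and comes back to the route at 20.

Further compounds
F1 | step 23 | C8 iodide of the C12,C4-diacetate (C8 epimers) | CC(=O)OC[C@]12C[C@H](O[Si](C)(C)C(C)(C)C)[C@H](OC(C)=O)C(C)(C)[C@]13CC(I)[C@H]2C(C)=C3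
F2 | step 17 | C12 2-chloroacrylate enone | C=C(Cl)C(=O)OC[C@]12C[C@H](O[Si](C)(C)C(C)(C)C)[C@H](OC(C)=O)C(C)(C)[C@H]1C(=O)C(C)=C2
F3 | step 17 | 11-silyloxy cyclopentadiene C12 2-chloroacrylate | C=C(Cl)C(=O)OC[C@]12C[C@H](O[Si](C)(C)C(C)(C)C)[C@H](OC(C)=O)C(C)(C)C1=C(O[Si](C)(C)C(C)(C)C)C(C)=C2
F4 | step 17 | C8-chloro lactone-bridged bicycloheptene silyl enol ether | O=C5OC[C@]12C[C@H](O[Si](C)(C)C(C)(C)C)[C@H](OC(C)=O)C(C)(C)[C@]13C[C@@]5(Cl)[C@H]2C(C)=C3O[Si](C)(C)C(C)(C)C
F5 | step 11 | C3-hydroxy C4-acetate of the bicyclic enone (cis to C12) | COc1ccc(COC[C@]23C[C@H](O)[C@H](OC(C)=O)C(C)(C)[C@H]2C(=O)C(C)=C3)cc1
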